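What stayed the same in the two earlier runs was the dissolved substrate: at 4.00 h it read 54.7% of the solid charged with 12 mM of partner and 53.8% with 18 mM, equal within the scatter, while about 30.6% of the charge still lay undissolved in the south-east run. Solid substrate dissolves up to a ceiling (its solubility), and dissolved substrate meets partner to give target, so I reckoned target as a concentration, not a percentage.

| setting | south-east | south | flask |
|---|---|---|---|
| solid substrate | 12 mM | 12 mM | 12 mM |
| partner | 12 mM | 18 mM | 8.40 mM |
| remark | run made earlier | run made earlier |  |
| time |  |  | 6.0 h |

| run | time / h | target / % | dissolved substrate / % |
|---|---|---|---|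
| south-east | 0.250 | 0.3 | 12.5 |
| south-east | 0.500 | 1.2 | 25.5 |
| south-east | 0.833 | 4.2 | 36.0 |
| south-east | 1.33 | 7.8 | 40.8 |
| south-east | 2.00 | 10.1 | 49.4 |
| south-east | 4.00 | 14.7 | 54.7 |
| south | 0.250 | 0.9 | 15.8 |
| south | 0.667 | 4.7 | 30.4 |
| south | 1.33 | 9.7 | 41.7 |
| south | 2.00 | 13.1 | 48.8 |
| south | 3.00 | 16.9 | 51.8 |
| south | 4.00 | 19.1 | 53.8 |

(standard deviation of a reading: 1 percentage point)

- how much target there is at 6.0 h, in percent of the solid substrate charged
- concentration of dissolved substrate in solution at 6.0 h, in percent of saturation

- a species is counted by the solid substrate in it: one side product counts as two
- given per volume of solution although it is solid: solid substrate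
- on the list of suspects stand: solid substrate <-> dissolved substrate; dissolved substrate + partner -> target; dissolved substrate + target -> side product; 2 partner -> self-condensation product; partner -> decomposition product; partner -> decomposed reagent
- at the start none of the solid substrate is in solution
- dissolved substrate means what is dissolved; the solid is not counted in it

I turned the settings one at a time, in logarithms. For partner, proportionality predicted a rise of 1.50 times from the south-east run to the south run, but the last readings rose 1.30 times. That is a read order of 0.646, so going down to 8.40 mM gave a factor of 0.794.

For time, the south run's hourly gain shrank by a read ratio of 0.579, a rough figure given the scatter. Two more hours at that ratio gave a factor of 1.11.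

For solid substrate, the flask charged the same 12 mM as both runs, so the factor was one. My rule, with partner and time held and while solid remains, was that c_target stays the same and the percentage is c_target divided by the charge.

So, starting from the south-east run's last reading of 14.7% and applying both factors, I reckoned c_target for the flask at 1.55 mM, the concentration of target at 6.0 h with solid left, which is 12.9% of this charge.

The forecast gave 12.8% of target, range 10.5% to 15%, and 97% of saturation, holding that “the solution should sit close to saturation”.

The flask gave 13.0%, which is 1.56 mM against my 1.55 mM, at 99.0% of saturation, by these steps:

    solid substrate ⇌ dissolved substrate, rate k1*(cs1 - [dissolved substrate]) while solid is left; crystals form when [dissolved substrate] > cs1 (solubility = 6.70 mM, k = 3.70 × 10⁻⁴ /s)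
    dissolved substrate + partner → target (k = 0.00750 /M/s)
    dissolved substrate + target → side product (k = 1.10 × 10⁻⁴ /M/s)
    2 partner → self-condensation product (k = 0.00540 /M/s)
    partner → decomposition product (k = 7.10 × 10⁻⁸ /s)
    partner → decomposed reagent (k = 9.10 × 10⁻⁵ /s)

The neighbour flask charged 48 mM of solid substrate, with all else as in the flask. I kept c_target at 1.55 mM, which over that charge makes 3.23%, a slope of minus one in logarithms. The neighbour flask gave 3.25%, or 1.56 mM of target, with 82.9% of its charge still solid and 6.63 mM dissolved.

Readings and results come from a simulation for substances that don't exist; the scatter is artificial.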